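**Retrosynthetic overview**

1. The target is read as robinetinidol-(4α→2′)-leucorobinetinidin. The last skeletal disconnection is ring C of the lower flavan at C4–C4a, closed by an intramolecular phenoxide aldol; the enabling feature is the free 7-OH of lower ring A, which sits para to C4a while the ring oxygen O1 is ortho to C4a, so C4a is the one phenoxide-activated carbon within six-ring reach of a C4 aldehyde.
2. The aldehyde chain (lower C2–C3–C4) comes from an (E)-cinnamyl alcohol: Sharpless epoxidation (catalysis), phenoxide opening at the benzylic carbon with inversion (lower O1–C2 bond), then oxidation of the primary alcohol.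
3. The cinnamyl alcohol comes from an aryl triflate (Stille coupling); the parent phenol OH first serves as the activating group that directs the interflavan Friedel–Crafts bond (upper C4 to the pyrogallol-ring carbon ortho to that OH).
4. The upper flavan (rings A, C and B with C2 and C3) is bought as (+)-dihydrorobinetin; NaBH4 gives the 3,4-diol, whose C4 cation is captured trans to 3-OH.
5. Ring order: upper rings A/C/B are present from the start, then lower ring B is joined (interflavan bond), lower ring A is attached as an aryl ether, lower ring C is closed (key step), and hydrogenolysis finishes.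

Key step: step 12

Remark (assumption): upper unit (2R,3S,4S), lower unit (2R,3S,4R); compounds 1, 4, 10 and 13 are taken as purchasable (10 and 13 are otherwise one step from propargyl alcohol and resorcinol).

**Route**

Step 1
Reactants: 1 (+)-dihydrorobinetin, (2R,3R)-3,7-dihydroxy-2-(3,4,5-trihydroxyphenyl)chroman-4-one
Product: 2 (2R,3R)-7-(benzyloxy)-3-hydroxy-2-[3,4,5-tris(benzyloxy)phenyl]chroman-4-one
Conditions: BnBr (4.4 equiv), K2CO3, DMF, rt, argon
Reagents that add atoms: benzyl bromide, BrCc1ccccc1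
Why: Williamson etherification of the four phenols under a weak base that leaves the secondary 3-OH untouched; no stereocenter is formed, and mild air-free conditions guard C2/C3 against ring-opening epimerisation.

Step 2
Reactants: 2 tetra-O-benzyl dihydrorobinetin
Product: 3 (2R,3S,4R)-7-(benzyloxy)-2-[3,4,5-tris(benzyloxy)phenyl]chroman-3,4-diol
Conditions: NaBH4, THF/MeOH, 0 °C
Reagents that add atoms: none
Why: Borohydride reduction of a 2,3-trans-dihydroflavonol, where axial hydride delivery gives the equatorial 4-OH trans to 3-OH (this centre is ionised again in step 4, so its configuration is not critical).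

Step 3
Reactants: 4 3,4,5-tris(benzyloxy)benzaldehyde
Product: 6 3,4,5-tris(benzyloxy)phenol, via aryl formate 5 (not isolated)
Conditions: mCPBA, CH2Cl2, rt; then K2CO3 (cat.), MeOH, rt
Reagents that add atoms: mCPBA, OOC(=O)c1cccc(Cl)c1
Why: Dakin-type Baeyer–Villiger oxidation in which the electron-rich aryl group migrates to oxygen, followed by methanolysis of the formate.

Step 4
Reactants: 3 tetra-O-benzyl flavan-3,4-diol; 6 3,4,5-tris(benzyloxy)phenol
Product: 7 (2R,3S,4S)-7-(benzyloxy)-4-[2,3,4-tris(benzyloxy)-6-hydroxyphenyl]-2-[3,4,5-tris(benzyloxy)phenyl]chroman-3-ol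
Conditions: BF3·OEt2 (0.3 equiv), threefold excess of the phenol, CH2Cl2, −40 to 0 °C
Reagents that add atoms: none
Why: Friedel–Crafts alkylation by the C4 benzylic cation of 3 (formed by loss of water) at the carbon ortho to the OH of 6, whose phloroglucinol-type activation makes it more nucleophilic than ring A of 3 and whose symmetry allows one regioisomer only; the arene enters trans to the 3-OH (4α), as is usual for 2,3-trans flavan-3,4-diol electrophiles, which sets upper C4 (S).

Step 5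
Reactants: 7 interflavan phenol
Product: 8 aryl triflate of 7 (triflate on the phenol ortho to the interflavan bond)
Conditions: PhNTf2, K2CO3, DMF, rt
Reagents that add atoms: N-phenylbis(trifluoromethanesulfonimide), FC(F)(F)S(=O)(=O)N(c1ccccc1)S(=O)(=O)C(F)(F)F
Why: Phenoxide-selective triflation (the aliphatic 3-OH is not ionised by carbonate), which turns the activating OH into a cross-coupling handle.

Step 6
Reactants: 8 aryl triflate
Product: 9 3-O-tert-butyldimethylsilyl ether of 8
Conditions: TBSOTf, 2,6-lutidine, CH2Cl2, 0 °C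
Reagents that add atoms: tert-butyldimethylsilyl triflate, CC(C)(C)[Si](C)(C)OS(=O)(=O)C(F)(F)F
Why: Silylation of the hindered secondary alcohol with a silyl triflate, so that this OH cannot later open the benzylic epoxide in a 6-exo mode.

Step 7
Reactants: 9 silylated aryl triflate; 10 (E)-3-(tributylstannyl)prop-2-en-1-ol
Product: 11 (E)-cinnamyl-type alcohol (the triflate replaced by (E)-CH=CH–CH2OH)
Conditions: Pd(PPh3)4 (10 mol %), LiCl (3 equiv), CuI (cat.), DMF, 80 °C
Reagents that add atoms: none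
Why: Stille coupling of an aryl triflate with an alkenylstannane, which proceeds with retention of the E geometry and tolerates the free allylic alcohol.

Step 8
Reactants: 11 (E)-allylic alcohol
Product: 12 (2S,3S)-epoxy alcohol
Conditions: Ti(OiPr)4 (10 mol %), L-(+)-diisopropyl tartrate (12 mol %), t-BuOOH, 4 Å molecular sieves, CH2Cl2, −20 °C
Reagents that add atoms: tert-butyl hydroperoxide, CC(C)(C)OO
Why: Sharpless asymmetric epoxidation of an (E)-cinnamyl-type alcohol, in which the titanium/L-(+)-tartrate catalyst (reagent control, the remote stereocenters play no part) delivers oxygen to give the (2S,3S)-epoxide.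

Step 9
Reactants: 12 epoxy alcohol; 13 3-(allyloxy)phenol
Product: 14 (2S,3R)-3-[3-(allyloxy)phenoxy]-3-aryl-propane-1,2-diol (upper 3-OTBS retained)
Conditions: Cs2CO3 (0.5 equiv), fourfold excess of the phenol, DMF, 60 °C
Reagents that add atoms: none
Why: SN2 opening of a 3-arylglycidol by a phenoxide at the benzylic carbon (benzylic activation, attack at the other carbon retarded by the adjacent CH2OH) with inversion, which sets lower C2 (R) and keeps lower C3 (S) from step 8; the weak base leaves the primary alcohol protonated and so holds back Payne rearrangement.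

Step 10
Reactants: 14 silyl ether diol
Product: 15 triol (upper 3-OH free)
Conditions: Bu4NF, THF, rt to 40 °C
Reagents that add atoms: none
Why: Fluoride-mediated cleavage of the alkyl silyl ether, to which the allyl and benzyl ethers are inert.

Step 11
Reactants: 15 triol
Product: 16 (2R,3R)-3-[3-(allyloxy)phenoxy]-2-hydroxy-3-aryl-propanal
Conditions: TEMPO (20 mol %), PhI(OAc)2 (1.1 equiv), CH2Cl2, 0 °C to rt; crude product used at once
Reagents that add atoms: none
Why: Oxoammonium (TEMPO) oxidation, selective for the primary over the two secondary alcohols, gives the α-hydroxy aldehyde without touching the electron-rich aryl ethers.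

Step 12
Reactants: 16 α-hydroxy aldehyde with allyl-protected lower ring A
Product: 18 hepta-O-benzyl target (lower unit 2R,3S,4R; free 7-OH on lower ring A), via phenoxide aldehyde 17 (not isolated)
Conditions: Pd(PPh3)4 (5 mol %), K2CO3 (3 equiv), degassed MeOH/THF, 0 °C to rt, argon
Reagents that add atoms: none
Why: Proposed new method: zerovalent palladium transfers the allyl group to methoxide and frees the potassium phenoxide of 17, whose carbon para to O− (the future C4a, also ortho to the ether oxygen O1) attacks the tethered aldehyde as a vinylogous enolate before the cyclohexadienone tautomerises back to the phenol; the closest known reaction type is the base-mediated Lederer–Manasse hydroxyalkylation of phenoxides by aldehydes (phenol aldol), here made intramolecular. Ring C of the lower unit (O1–C2–C3–C4–C4a–C8a) closes in a 6-exo-trig mode at the C4 carbonyl. The new C4 stereocenter is set by substrate control from C2 and C3: in a half-chair transition state with the C2 aryl group and the C3 hydroxyl equatorial the carbonyl oxygen takes the pseudo-equatorial position, and both this arrangement and a dipole-opposed Cornforth arrangement place the new 4-OH trans to the 3-OH (4R), whereas a chelated arrangement would lead to the cis diol and potassium in methanol does not chelate. Regioselectivity (C4a rather than the carbon between the two ring-A oxygens) rests on para attack of a free phenoxide in a protic solvent and on the crowding of the alternative site, and chemoselectivity rests on the fact that only lower ring A carries a phenoxide while both pyrogallol rings and upper ring A stay benzyl-protected. The weak base, low temperature and absence of a Lewis acid are chosen to keep the 4-hydroxybenzylic alcohol from ionising and to limit β-elimination of the aryloxide from the enolisable aldehyde.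

Step 13
Reactants: 18 hepta-O-benzyl target
Product: 19 target, robinetinidol-(4α→2′)-leucorobinetinidin
Conditions: H2 (1 atm), Pd(OH)2/C, THF/MeOH, rt, neutral, short reaction time
Reagents that add atoms: none
Why: Hydrogenolysis of the seven aryl benzyl ethers under neutral conditions, under which the cyclic benzylic C2–O1 bonds of flavans are known to persist.

**Compound list**

Abbreviations used in names: U(OH) = (2R,3S,4S)-7-(benzyloxy)-3-hydroxy-2-[3,4,5-tris(benzyloxy)phenyl]chroman-4-yl; U(TBS) = the same unit with 3-(tert-butyldimethylsilyloxy).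

1 | (+)-dihydrorobinetin, (2R,3R)-3,7-dihydroxy-2-(3,4,5-trihydroxyphenyl)chroman-4-one | Oc1ccc2c(c1)O[C@H](c1cc(O)c(O)c(O)c1)[C@@H](O)C2=O | starting material

2 | (2R,3R)-7-(benzyloxy)-3-hydroxy-2-[3,4,5-tris(benzyloxy)phenyl]chroman-4-one | c1ccccc1COc1ccc2c(c1)O[C@H](c1cc(OCc3ccccc3)c(OCc3ccccc3)c(OCc3ccccc3)c1)[C@@H](O)C2=O | intermediate

3 | (2R,3S,4R)-7-(benzyloxy)-2-[3,4,5-tris(benzyloxy)phenyl]chroman-3,4-diol | c1ccccc1COc1ccc2c(c1)O[C@H](c1cc(OCc3ccccc3)c(OCc3ccccc3)c(OCc3ccccc3)c1)[C@@H](O)[C@@H]2O | intermediate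

4 | 3,4,5-tris(benzyloxy)benzaldehyde | O=Cc1cc(OCc2ccccc2)c(OCc2ccccc2)c(OCc2ccccc2)c1 | starting material

5 | 3,4,5-tris(benzyloxy)phenyl formate | O=COc1cc(OCc2ccccc2)c(OCc2ccccc2)c(OCc2ccccc2)c1 | intermediate

6 | 3,4,5-tris(benzyloxy)phenol | Oc1cc(OCc2ccccc2)c(OCc2ccccc2)c(OCc2ccccc2)c1 | intermediate

7 | (2R,3S,4S)-7-(benzyloxy)-4-[2,3,4-tris(benzyloxy)-6-hydroxyphenyl]-2-[3,4,5-tris(benzyloxy)phenyl]chroman-3-ol | c1ccccc1COc1ccc2c(c1)O[C@H](c1cc(OCc3ccccc3)c(OCc3ccccc3)c(OCc3ccccc3)c1)[C@@H](O)[C@@H]2c1c(O)cc(OCc2ccccc2)c(OCc2ccccc2)c1OCc1ccccc1 | intermediate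

8 | 3,4,5-tris(benzyloxy)-2-U(OH)-phenyl trifluoromethanesulfonate | c1ccccc1COc1ccc2c(c1)O[C@H](c1cc(OCc3ccccc3)c(OCc3ccccc3)c(OCc3ccccc3)c1)[C@@H](O)[C@@H]2c1c(OS(=O)(=O)C(F)(F)F)cc(OCc2ccccc2)c(OCc2ccccc2)c1OCc1ccccc1 | intermediate

9 | 3,4,5-tris(benzyloxy)-2-U(TBS)-phenyl trifluoromethanesulfonate | c1ccccc1COc1ccc2c(c1)O[C@H](c1cc(OCc3ccccc3)c(OCc3ccccc3)c(OCc3ccccc3)c1)[C@@H](O[Si](C)(C)C(C)(C)C)[C@@H]2c1c(OS(=O)(=O)C(F)(F)F)cc(OCc2ccccc2)c(OCc2ccccc2)c1OCc1ccccc1 | intermediate

10 | (E)-3-(tributylstannyl)prop-2-en-1-ol | OC/C=C/[Sn](CCCC)(CCCC)CCCC | starting material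

11 | (E)-3-[3,4,5-tris(benzyloxy)-2-U(TBS)-phenyl]prop-2-en-1-ol | c1ccccc1COc1ccc2c(c1)O[C@H](c1cc(OCc3ccccc3)c(OCc3ccccc3)c(OCc3ccccc3)c1)[C@@H](O[Si](C)(C)C(C)(C)C)[C@@H]2c1c(/C=C/CO)cc(OCc2ccccc2)c(OCc2ccccc2)c1OCc1ccccc1 | intermediate

12 | [(2S,3S)-3-[3,4,5-tris(benzyloxy)-2-U(TBS)-phenyl]oxiran-2-yl]methanol | c1ccccc1COc1ccc2c(c1)O[C@H](c1cc(OCc3ccccc3)c(OCc3ccccc3)c(OCc3ccccc3)c1)[C@@H](O[Si](C)(C)C(C)(C)C)[C@@H]2c1c([C@@H]3O[C@H]3CO)cc(OCc2ccccc2)c(OCc2ccccc2)c1OCc1ccccc1 | intermediate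

13 | 3-(allyloxy)phenol | Oc1cccc(OCC=C)c1 | starting material

14 | (2S,3R)-3-[3-(allyloxy)phenoxy]-3-[3,4,5-tris(benzyloxy)-2-U(TBS)-phenyl]propane-1,2-diol | c1ccccc1COc1ccc2c(c1)O[C@H](c1cc(OCc3ccccc3)c(OCc3ccccc3)c(OCc3ccccc3)c1)[C@@H](O[Si](C)(C)C(C)(C)C)[C@@H]2c1c([C@@H](Oc2cccc(OCC=C)c2)[C@@H](O)CO)cc(OCc2ccccc2)c(OCc2ccccc2)c1OCc1ccccc1 | intermediate

15 | (2S,3R)-3-[3-(allyloxy)phenoxy]-3-[3,4,5-tris(benzyloxy)-2-U(OH)-phenyl]propane-1,2-diol | c1ccccc1COc1ccc2c(c1)O[C@H](c1cc(OCc3ccccc3)c(OCc3ccccc3)c(OCc3ccccc3)c1)[C@@H](O)[C@@H]2c1c([C@@H](Oc2cccc(OCC=C)c2)[C@@H](O)CO)cc(OCc2ccccc2)c(OCc2ccccc2)c1OCc1ccccc1 | intermediate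

16 | (2R,3R)-3-[3-(allyloxy)phenoxy]-2-hydroxy-3-[3,4,5-tris(benzyloxy)-2-U(OH)-phenyl]propanal | c1ccccc1COc1ccc2c(c1)O[C@H](c1cc(OCc3ccccc3)c(OCc3ccccc3)c(OCc3ccccc3)c1)[C@@H](O)[C@@H]2c1c([C@@H](Oc2cccc(OCC=C)c2)[C@@H](O)C=O)cc(OCc2ccccc2)c(OCc2ccccc2)c1OCc1ccccc1 | intermediate

17 | (2R,3R)-2-hydroxy-3-(3-hydroxyphenoxy)-3-[3,4,5-tris(benzyloxy)-2-U(OH)-phenyl]propanal (present as its potassium phenoxide) | c1ccccc1COc1ccc2c(c1)O[C@H](c1cc(OCc3ccccc3)c(OCc3ccccc3)c(OCc3ccccc3)c1)[C@@H](O)[C@@H]2c1c([C@@H](Oc2cccc(O)c2)[C@@H](O)C=O)cc(OCc2ccccc2)c(OCc2ccccc2)c1OCc1ccccc1 | intermediate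

18 | (2R,3S,4R)-2-[3,4,5-tris(benzyloxy)-2-U(OH)-phenyl]chroman-3,4,7-triol | c1ccccc1COc1ccc2c(c1)O[C@H](c1cc(OCc3ccccc3)c(OCc3ccccc3)c(OCc3ccccc3)c1)[C@@H](O)[C@@H]2c1c([C@H]2Oc3cc(O)ccc3[C@@H](O)[C@@H]2O)cc(OCc2ccccc2)c(OCc2ccccc2)c1OCc1ccccc1 | intermediate

19 | (2R,3S,4R)-2-{3,4,5-trihydroxy-2-[(2R,3S,4S)-3,7-dihydroxy-2-(3,4,5-trihydroxyphenyl)chroman-4-yl]phenyl}chroman-3,4,7-triol | Oc1ccc2c(c1)O[C@H](c1cc(O)c(O)c(O)c1)[C@@H](O)[C@@H]2c1c([C@H]2Oc3cc(O)ccc3[C@@H](O)[C@@H]2O)cc(O)c(O)c1O | target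

**Step count**

Total steps: 13. Longest linear sequence: 12 steps (steps 1, 2 and 4–13 from compound 1); step 3 is a one-step side branch.

**Three steps most likely to fail**

Step 12 (proposed new method). β-Elimination of the aryloxide or epimerisation next to the aldehyde may outrun ring closure, or facial selectivity at C4 may be low. The fallback uses known chemistry and activates the electrophile instead of the nucleophile. It sets out from 16 with the allyl ether kept: a Lewis-acid-promoted intramolecular Friedel–Crafts hydroxyalkylation (BF3·OEt2, CH2Cl2, −78 °C, attack para to the allyloxy group) should give the 7-O-allyl chromanol F1. Deallylation with zerovalent palladium (Pd(PPh3)4, K2CO3, MeOH) then comes back to the route at 18.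

Step 9. Bimolecular substitution at the crowded benzylic carbon (ortho to the flavanyl group) may be slow, so that attack at the other epoxide carbon or Payne-type isomerisation takes over. The fallback forms the aryl–oxygen bond at the arene carbon instead and sets out from 12. Ti(OiPr)4-templated opening with benzoic acid at the benzylic carbon (inversion) should give the benzoate diol F2. 2,2-Dimethoxypropane with pyridinium p-toluenesulfonate then gives the acetonide benzoate F3, and K2CO3 in MeOH frees the benzylic alcohol F4. Copper-catalysed Ullmann-type O-arylation with 1-(allyloxy)-3-iodobenzene (CuI, 3,4,7,8-tetramethyl-1,10-phenanthroline, Cs2CO3, toluene, 110 °C; retention at the carbinol) should give the aryl ether acetonide F5. Aqueous acetic acid removes the acetonide and comes back to the route at 14.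

Step 13. Over-reduction may occur, that is, hydrogenolysis of the lower 4-hydroxybenzylic C4–OH along with the benzyl ethers. The fallback takes C4 through the ketone level and sets out from 18. MnO2 (CH2Cl2) should oxidise the activated benzylic alcohol to the chromanone F6. Hydrogenolysis (H2, Pd(OH)2/C) then gives the free dihydroflavonol-type ketone F7. NaBH4 reduction, known to give the 2,3-trans-3,4-trans diol, comes back to the route at 19; this sequence would also correct a wrong C4 configuration from step 12.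

**Further compounds**

F1 | step 12 | (2R,3S,4R)-7-(allyloxy)-2-[3,4,5-tris(benzyloxy)-2-U(OH)-phenyl]chroman-3,4-diol | c1ccccc1COc1ccc2c(c1)O[C@H](c1cc(OCc3ccccc3)c(OCc3ccccc3)c(OCc3ccccc3)c1)[C@@H](O)[C@@H]2c1c([C@H]2Oc3cc(OCC=C)ccc3[C@@H](O)[C@@H]2O)cc(OCc2ccccc2)c(OCc2ccccc2)c1OCc1ccccc1
F2 | step 9 | (1R,2S)-2,3-dihydroxy-1-[3,4,5-tris(benzyloxy)-2-U(TBS)-phenyl]propyl benzoate | c1ccccc1COc1ccc2c(c1)O[C@H](c1cc(OCc3ccccc3)c(OCc3ccccc3)c(OCc3ccccc3)c1)[C@@H](O[Si](C)(C)C(C)(C)C)[C@@H]2c1c([C@@H](OC(=O)c2ccccc2)[C@@H](O)CO)cc(OCc2ccccc2)c(OCc2ccccc2)c1OCc1ccccc1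
F3 | step 9 | (R)-[(S)-2,2-dimethyl-1,3-dioxolan-4-yl][3,4,5-tris(benzyloxy)-2-U(TBS)-phenyl]methyl benzoate | c1ccccc1COc1ccc2c(c1)O[C@H](c1cc(OCc3ccccc3)c(OCc3ccccc3)c(OCc3ccccc3)c1)[C@@H](O[Si](C)(C)C(C)(C)C)[C@@H]2c1c([C@@H](OC(=O)c2ccccc2)[C@@H]2COC(C)(C)O2)cc(OCc2ccccc2)c(OCc2ccccc2)c1OCc1ccccc1
F4 | step 9 | (R)-[(S)-2,2-dimethyl-1,3-dioxolan-4-yl][3,4,5-tris(benzyloxy)-2-U(TBS)-phenyl]methanol | c1ccccc1COc1ccc2c(c1)O[C@H](c1cc(OCc3ccccc3)c(OCc3ccccc3)c(OCc3ccccc3)c1)[C@@H](O[Si](C)(C)C(C)(C)C)[C@@H]2c1c([C@@H](O)[C@@H]2COC(C)(C)O2)cc(OCc2ccccc2)c(OCc2ccccc2)c1OCc1ccccc1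
F5 | step 9 | (S)-4-{(R)-[3-(allyloxy)phenoxy][3,4,5-tris(benzyloxy)-2-U(TBS)-phenyl]methyl}-2,2-dimethyl-1,3-dioxolane | c1ccccc1COc1ccc2c(c1)O[C@H](c1cc(OCc3ccccc3)c(OCc3ccccc3)c(OCc3ccccc3)c1)[C@@H](O[Si](C)(C)C(C)(C)C)[C@@H]2c1c([C@@H](Oc2cccc(OCC=C)c2)[C@@H]2COC(C)(C)O2)cc(OCc2ccccc2)c(OCc2ccccc2)c1OCc1ccccc1
F6 | step 13 | (2R,3R)-3,7-dihydroxy-2-[3,4,5-tris(benzyloxy)-2-U(OH)-phenyl]chroman-4-one | c1ccccc1COc1ccc2c(c1)O[C@H](c1cc(OCc3ccccc3)c(OCc3ccccc3)c(OCc3ccccc3)c1)[C@@H](O)[C@@H]2c1c([C@H]2Oc3cc(O)ccc3C(=O)[C@@H]2O)cc(OCc2ccccc2)c(OCc2ccccc2)c1OCc1ccccc1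
F7 | step 13 | robinetinidol-(4α→2′)-dihydrorobinetin, (2R,3R)-3,7-dihydroxy-2-{3,4,5-trihydroxy-2-[(2R,3S,4S)-3,7-dihydroxy-2-(3,4,5-trihydroxyphenyl)chroman-4-yl]phenyl}chroman-4-one | Oc1ccc2c(c1)O[C@H](c1cc(O)c(O)c(O)c1)[C@@H](O)[C@@H]2c1c([C@H]2Oc3cc(O)ccc3C(=O)[C@@H]2O)cc(O)c(O)c1O
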